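**Plan** (TBS = tert-butyldimethylsilyl; ring numbering C1 = CMe2, C2 = C=O, C3, C4, C5 = C(OH)Me, C6 = CH; chain C7, C8, C9 = C(OH)Me, C10, C11 = OCH2)
1. Retrosynthesis: cut the aryl ether O–C11 first, then return one C1 methyl to a formyl group and C3–C4 to an alkene, then cut the ring bonds C1–C2 and C5–C6.
2. Enabling feature: the C2 carbonyl and the C5 hydroxyl stand 1,4 across the six-membered ring, so the ring is the opened form of a 7-oxabicyclo[2.2.1]heptene with oxygen bridging C2 and C5. C2–C5 plus that oxygen are a 5-methylfuran bearing a silyloxy group on C2.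
3. Forward: (R)-linalool is taken in four steps to an (E)-2-methyl enal holding C1 and C6–C11, and α-angelica lactone gives the silyloxyfuran. Their cycloaddition and bridge opening form the only carbocycle.
4. End game: the formyl group becomes the second C1 methyl via a dithiolane and Raney Ni (which also saturates C3=C4), the silyl ethers are removed, and umbelliferone is attached last by a Mitsunobu reaction.
5. Stereochemistry: C9 comes from (R)-linalool. C5 and C6 are set in the cycloaddition: relative by the formyl-exo/chain-endo topology, absolute by a chiral oxazaborolidinium catalyst. The C1 centre is erased.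

Key step: step 6

Assumption: the (S)-configured oxazaborolidinium catalyst is taken to deliver the furan to the required enal face (formyl C–H···O binding model for 2-substituted enals); if a trial shows the opposite sense, its (R)-enantiomer is used and nothing else changes.

**Step 1**
Reactants: 1 α-angelica lactone
Product: 2 2-[(tert-butyldimethylsilyl)oxy]-5-methylfuran
Conditions: TBSOTf (1.1 equiv), Et3N (1.3 equiv), CH2Cl2, 0 °C
Reagents that add atoms: tert-butyldimethylsilyl trifluoromethanesulfonate, CC(C)(C)[Si](C)(C)OS(=O)(=O)C(F)(F)F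
Why: Soft enolisation of the enol lactone and O-silylation of the dienolate should give the aromatic 2-silyloxyfuran, the standard silyl dienol ether formation from butenolides.

**Step 2**
Reactants: 3 (R)-linalool
Product: 5 (3R)-3,7-dimethyloct-6-ene-1,3-diol, via alkylborane 4 (not isolated)
Conditions: 9-BBN (2.2 equiv), THF, 0 °C → rt; then NaOH (aq), H2O2 (30%), 0 °C → rt
Reagents that add atoms: 9-borabicyclo[3.3.1]nonane, B1C2CCCC1CCC2 (its boron stays only in 4); hydrogen peroxide, OO (oxygen of the new hydroxyl)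
Why: In this hydroboration–oxidation the hindered borane should add anti-Markovnikov to the monosubstituted vinyl group much faster than to the trisubstituted alkene, and oxidation with retention leaves the carbinol centre untouched.

**Step 3**
Reactants: 5 (3R)-3,7-dimethyloct-6-ene-1,3-diol
Product: 6 (3R)-1,3-bis[(tert-butyldimethylsilyl)oxy]-3,7-dimethyloct-6-ene
Conditions: TBSOTf (2.5 equiv), 2,6-lutidine (4 equiv), CH2Cl2, 0 °C → rt
Reagents that add atoms: tert-butyldimethylsilyl trifluoromethanesulfonate, CC(C)(C)[Si](C)(C)OS(=O)(=O)C(F)(F)F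
Why: The silyl triflate should silylate the primary and the hindered tertiary hydroxyl alike (silyl ether formation), so that one kind of protecting group is removed later in one operation.

**Step 4**
Reactants: 6 (3R)-1,3-bis[(tert-butyldimethylsilyl)oxy]-3,7-dimethyloct-6-ene
Product: 8 (4R)-4,6-bis[(tert-butyldimethylsilyl)oxy]-4-methylhexanal, via ozonide 7 (not isolated)
Conditions: O3, CH2Cl2, −78 °C; then PPh3, −78 °C → rt
Reagents that add atoms: ozone, [O-][O+]=O
Why: Ozonolysis with reductive work-up should cleave the only C=C bond to the aldehyde and acetone, silyl ethers being inert to ozone and PPh3.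

**Step 5**
Reactants: 8 (4R)-4,6-bis[(tert-butyldimethylsilyl)oxy]-4-methylhexanal; 9 2-(triphenylphosphoranylidene)propanal
Product: 10 (2E,6R)-6,8-bis[(tert-butyldimethylsilyl)oxy]-2,6-dimethyloct-2-enal
Conditions: 9 (1.5 equiv), toluene, 90 °C
Reagents that add atoms: none
Why: The stabilised formyl ylide should give the (E)-2-methyl enal in a Wittig reaction and is too unreactive to add to the conjugated product.

**Step 6**
Reactants: 2 2-[(tert-butyldimethylsilyl)oxy]-5-methylfuran; 10 (2E,6R)-6,8-bis[(tert-butyldimethylsilyl)oxy]-2,6-dimethyloct-2-enal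
Product: 12 (1R,5S,6S)-6-[(3R)-3,5-bis[(tert-butyldimethylsilyl)oxy]-3-methylpentyl]-5-hydroxy-1,5-dimethyl-2-oxocyclohex-3-ene-1-carbaldehyde, via bridged silyl ketal 11 (not isolated)
Conditions: 2 (2 equiv), (S)-1-(2-methylphenyl)-3,3-diphenyltetrahydro-1H,3H-pyrrolo[1,2-c][1,3,2]oxazaborole·HNTf2 (20 mol %), CH2Cl2, −78 → −40 °C; then AcOH/THF/H2O, 0 °C
Reagents that add atoms: none
Why: Proposed new method: the boron cation binds the formyl oxygen of 10, furan C5 (the vinylogous terminus of the silyl ketene acetal) attacks C6 (β) while furan C2, which carries the silyloxy group, joins C1 (α), either in a single asynchronous [4+2] event or by Mukaiyama–Michael addition whose boron enolate then closes 6-(enolexo)-exo-trig onto the silyloxocarbenium carbon, and dilute acid then ionises the strained silyl ketal 11 at its C2–O bridge bond to release the C2 ketone and the C5 hydroxyl, loss of water to a phenol being blocked because C1 and C5 are fully substituted. The closest known reaction types are chiral boron Lewis acid-catalysed Diels–Alder reactions of furans with 2-substituted acroleins, the cycloaddition–ring opening of 2-silyloxyfurans with strongly activated dienophiles, and vinylogous Mukaiyama–Michael additions of 2-silyloxyfurans, none of them shown with a trisubstituted enal. The only ring, the carbocycle C1–C6, closes by this intermolecular [4+2] union of the four furan carbons with the enal C=C bond. C5 and C6 are set relative to each other by the transition-state topology, in which the 2-methyl group of the enal lies endo and the formyl group exo, as is usual for 2-methyl enals, so the chain on C6 is anti to the oxygen bridge and ends trans to the C5 hydroxyl; the absolute sense comes from the catalyst, which must leave the C1-Re/C6-Si face of the bound s-trans enal open, the remote C9 having no say, and C1, fixed by the (E) geometry, is erased in step 8. The step needs C5-to-β regiochemistry, which the polarity of the two partners secures, and 1,4- rather than 1,2-attack, for which the hindered, catalyst-bound formyl group is relied on. Material that keeps the silyl group on the C5 oxygen, or rests as the lactol between the cis C5 hydroxyl and the formyl group, is carried on and converges in steps 7 and 9.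

**Step 7**
Reactants: 12 (1R,5S,6S)-6-[(3R)-3,5-bis[(tert-butyldimethylsilyl)oxy]-3-methylpentyl]-5-hydroxy-1,5-dimethyl-2-oxocyclohex-3-ene-1-carbaldehyde
Product: 13 (4S,5S,6S)-5-[(3R)-3,5-bis[(tert-butyldimethylsilyl)oxy]-3-methylpentyl]-6-(1,3-dithiolan-2-yl)-4-hydroxy-4,6-dimethylcyclohex-2-en-1-one
Conditions: HS(CH2)2SH (1.3 equiv), BF3·OEt2 (0.3 equiv), CH2Cl2, −30 → 0 °C
Reagents that add atoms: ethane-1,2-dithiol, SCCS
Why: Lewis acid-catalysed dithioacetalisation should take the aldehyde (also from its lactol form) much faster than the enone carbonyl, which is conjugated and flanked by the quaternary C1, and any thiol that adds to the enone β-carbon would be stripped off again in step 8.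

**Step 8**
Reactants: 13 (4S,5S,6S)-5-[(3R)-3,5-bis[(tert-butyldimethylsilyl)oxy]-3-methylpentyl]-6-(1,3-dithiolan-2-yl)-4-hydroxy-4,6-dimethylcyclohex-2-en-1-one
Product: 14 (3S,4S)-3-[(3R)-3,5-bis[(tert-butyldimethylsilyl)oxy]-3-methylpentyl]-4-hydroxy-2,2,4-trimethylcyclohexan-1-one
Conditions: Raney Ni (W-2, excess), EtOH, rt
Reagents that add atoms: none
Why: Raney Ni desulfurisation (Mozingo-type) should cleave both C–S bonds to leave the second C1 methyl group, while its adsorbed hydrogen saturates the conjugated C3=C4 bond without creating a stereocentre and the hindered ketone survives at room temperature.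

**Step 9**
Reactants: 14 (3S,4S)-3-[(3R)-3,5-bis[(tert-butyldimethylsilyl)oxy]-3-methylpentyl]-4-hydroxy-2,2,4-trimethylcyclohexan-1-one
Product: 15 (3S,4S)-3-[(3R)-3,5-dihydroxy-3-methylpentyl]-4-hydroxy-2,2,4-trimethylcyclohexan-1-one
Conditions: aq. HF (48%), MeCN, 0 °C → rt
Reagents that add atoms: none
Why: Fluoride-driven desilylation should cleave the primary and, more slowly, the tertiary silyl ether, while the ketone and the tertiary alcohols tolerate dilute HF at room temperature.

**Step 10**
Reactants: 15 (3S,4S)-3-[(3R)-3,5-dihydroxy-3-methylpentyl]-4-hydroxy-2,2,4-trimethylcyclohexan-1-one; 16 umbelliferone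
Product: 17 7-{[(3R)-3-hydroxy-5-[(1S,6S)-6-hydroxy-2,2,6-trimethyl-3-oxocyclohexyl]-3-methylpentyl]oxy}-2H-chromen-2-one
Conditions: 16 (1.2 equiv), PPh3, DIAD, THF, 0 °C → rt
Reagents that add atoms: none
Why: In the Mitsunobu reaction only the primary hydroxyl should form an alkoxyphosphonium ion that the acidic 7-hydroxycoumarin displaces, the two tertiary hydroxyls being too hindered, and no stereocentre is touched.

**Compound list**
1 | α-angelica lactone (5-methylfuran-2(3H)-one) | CC1=CCC(=O)O1 | starting material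
2 | 2-[(tert-butyldimethylsilyl)oxy]-5-methylfuran | Cc1ccc(O[Si](C)(C)C(C)(C)C)o1 | intermediate
3 | (R)-linalool, (3R)-3,7-dimethylocta-1,6-dien-3-ol | C=C[C@](C)(O)CCC=C(C)C | starting material
4 | 9-[(3S)-3-hydroxy-3,7-dimethyloct-6-en-1-yl]-9-borabicyclo[3.3.1]nonane (not isolated; same spatial arrangement as 3) | B1(CC[C@](C)(O)CCC=C(C)C)C2CCCC1CCC2 | intermediate
5 | (3R)-3,7-dimethyloct-6-ene-1,3-diol | OCC[C@](C)(O)CCC=C(C)C | intermediate
6 | (3R)-1,3-bis[(tert-butyldimethylsilyl)oxy]-3,7-dimethyloct-6-ene | CC(C)(C)[Si](C)(C)OCC[C@](C)(O[Si](C)(C)C(C)(C)C)CCC=C(C)C | intermediate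
7 | 5-[(3R)-3,5-bis[(tert-butyldimethylsilyl)oxy]-3-methylpentyl]-3,3-dimethyl-1,2,4-trioxolane (ozonide, not isolated, both epimers at the ring CH) | CC1(C)OOC(CC[C@@](C)(O[Si](C)(C)C(C)(C)C)CCO[Si](C)(C)C(C)(C)C)O1 | intermediate
8 | (4R)-4,6-bis[(tert-butyldimethylsilyl)oxy]-4-methylhexanal | O=CCC[C@@](C)(O[Si](C)(C)C(C)(C)C)CCO[Si](C)(C)C(C)(C)C | intermediate
9 | 2-(triphenylphosphoranylidene)propanal | CC(C=O)=P(c1ccccc1)(c1ccccc1)c1ccccc1 | starting material
10 | (2E,6R)-6,8-bis[(tert-butyldimethylsilyl)oxy]-2,6-dimethyloct-2-enal | O=C/C(C)=C/CC[C@@](C)(O[Si](C)(C)C(C)(C)C)CCO[Si](C)(C)C(C)(C)C | intermediate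
11 | 3-endo-[(3R)-3,5-bis[(tert-butyldimethylsilyl)oxy]-3-methylpentyl]-1-[(tert-butyldimethylsilyl)oxy]-2-endo,4-dimethyl-7-oxabicyclo[2.2.1]hept-5-ene-2-exo-carbaldehyde (not isolated) | C[C@@]1(C=O)[C@@]2(O[Si](C)(C)C(C)(C)C)C=C[C@](C)(O2)[C@H]1CC[C@@](C)(O[Si](C)(C)C(C)(C)C)CCO[Si](C)(C)C(C)(C)C | intermediate
12 | (1R,5S,6S)-6-[(3R)-3,5-bis[(tert-butyldimethylsilyl)oxy]-3-methylpentyl]-5-hydroxy-1,5-dimethyl-2-oxocyclohex-3-ene-1-carbaldehyde | C[C@@]1(C=O)C(=O)C=C[C@](C)(O)[C@H]1CC[C@@](C)(O[Si](C)(C)C(C)(C)C)CCO[Si](C)(C)C(C)(C)C | intermediate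
13 | (4S,5S,6S)-5-[(3R)-3,5-bis[(tert-butyldimethylsilyl)oxy]-3-methylpentyl]-6-(1,3-dithiolan-2-yl)-4-hydroxy-4,6-dimethylcyclohex-2-en-1-one | C[C@@]1(C2SCCS2)C(=O)C=C[C@](C)(O)[C@H]1CC[C@@](C)(O[Si](C)(C)C(C)(C)C)CCO[Si](C)(C)C(C)(C)C | intermediate
14 | (3S,4S)-3-[(3R)-3,5-bis[(tert-butyldimethylsilyl)oxy]-3-methylpentyl]-4-hydroxy-2,2,4-trimethylcyclohexan-1-one | CC1(C)C(=O)CC[C@](C)(O)[C@H]1CC[C@@](C)(O[Si](C)(C)C(C)(C)C)CCO[Si](C)(C)C(C)(C)C | intermediate
15 | (3S,4S)-3-[(3R)-3,5-dihydroxy-3-methylpentyl]-4-hydroxy-2,2,4-trimethylcyclohexan-1-one | CC1(C)C(=O)CC[C@](C)(O)[C@H]1CC[C@@](C)(O)CCO | intermediate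
16 | umbelliferone (7-hydroxy-2H-chromen-2-one) | O=c1ccc2ccc(O)cc2o1 | starting material
17 | 7-{[(3R)-3-hydroxy-5-[(1S,6S)-6-hydroxy-2,2,6-trimethyl-3-oxocyclohexyl]-3-methylpentyl]oxy}-2H-chromen-2-one | CC1(C)C(=O)CC[C@](C)(O)[C@H]1CC[C@@](C)(O)CCOc1ccc2ccc(=O)oc2c1 | target

**Total step count:** 10
**Longest linear sequence:** 9 steps (3 → 17, steps 2–10)

**Steps most likely to fail**

Step 6 (new method). The furan may add to the formyl carbon instead of the double bond, the sequence may stop after the first C–C bond without ring closure, and control of the enal face or of the exo/endo mode may be poor. The fallback uses known reactions, sets out from aldehyde 8 and furan 2, and rejoins the route at 14. Wittig reaction of 8 with (triphenylphosphoranylidene)acetaldehyde should give the α-unsubstituted (E)-enal F1. An iminium-catalysed vinylogous Mukaiyama–Michael addition of 2 follows (2,4-dinitrobenzoic acid salt of 5-benzyl-2-tert-butyl-3-methylimidazolidin-4-one, enantiomer chosen for the required face, CH2Cl2/H2O, −70 °C). This reaction is known for 5-methyl-2-silyloxyfurans with β-alkyl enals and is expected to favour the syn adduct needed here, setting C5 and C6 in the butenolide aldehyde F2. Pinnick oxidation gives the butenolide acid F3, and allyl bromide/K2CO3 gives its allyl ester F4. LiHMDS should then close the C1–C2 bond by Dieckmann-type attack of the ester enolate on the lactone carbonyl, which frees the C5 hydroxyl and leaves the allyl β-keto ester F5. Pd(PPh3)4 with morpholine removes the allyl ester with loss of CO2 to give the 6-unsubstituted enone F6. LDA/MeI applied twice methylates C1, the only enolisable position, through the monomethyl enone F7 to the 6,6-dimethyl enone F8. H2 over Pd/C then saturates C3=C4 and gives 14.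

Step 7. The dithiol may also attack the enone carbonyl, the Lewis acid may dehydrate the tertiary allylic alcohol or strip silyl ethers, and the lactol form may resist opening. The fallback sets out from 12, rejoins at 14 and bypasses step 8 as well. K2CO3 in MeOH should cleave the non-enolisable β-keto aldehyde by retro-Claisen deformylation to the 6-methyl enone F9 (C1 epimers, the same compound as F7). LDA (2.2 equiv) and MeI then give the 6,6-dimethyl enone F10 (the same compound as F8), and H2 over Pd/C gives 14.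

Step 8. The nickel may also reduce the hindered ketone or leave part of the C3=C4 bond untouched, so that mixtures of oxidation levels result. The fallback sets out from 13 and rejoins at 14. The reduction is driven deliberately to completion (Raney Ni, H2, EtOH, 50 °C) to the ring diol F11 (C2 epimers), and Dess–Martin periodinane then reoxidises the secondary alcohol, the tertiary ones being inert, to 14.

**Further compounds**
F1 | step 6 | (2E,6R)-6,8-bis[(tert-butyldimethylsilyl)oxy]-6-methyloct-2-enal | O=C/C=C/CC[C@@](C)(O[Si](C)(C)C(C)(C)C)CCO[Si](C)(C)C(C)(C)C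
F2 | step 6 | (3S,6R)-6,8-bis[(tert-butyldimethylsilyl)oxy]-6-methyl-3-[(2R)-2-methyl-5-oxo-2,5-dihydrofuran-2-yl]octanal | O=CC[C@H](CC[C@@](C)(O[Si](C)(C)C(C)(C)C)CCO[Si](C)(C)C(C)(C)C)[C@@]1(C)OC(=O)C=C1
F3 | step 6 | (3S,6R)-6,8-bis[(tert-butyldimethylsilyl)oxy]-6-methyl-3-[(2R)-2-methyl-5-oxo-2,5-dihydrofuran-2-yl]octanoic acid | OC(=O)C[C@H](CC[C@@](C)(O[Si](C)(C)C(C)(C)C)CCO[Si](C)(C)C(C)(C)C)[C@@]1(C)OC(=O)C=C1
F4 | step 6 | allyl (3S,6R)-6,8-bis[(tert-butyldimethylsilyl)oxy]-6-methyl-3-[(2R)-2-methyl-5-oxo-2,5-dihydrofuran-2-yl]octanoate | C=CCOC(=O)C[C@H](CC[C@@](C)(O[Si](C)(C)C(C)(C)C)CCO[Si](C)(C)C(C)(C)C)[C@@]1(C)OC(=O)C=C1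
F5 | step 6 | allyl 6-[(3R)-3,5-bis[(tert-butyldimethylsilyl)oxy]-3-methylpentyl]-5-hydroxy-5-methyl-2-oxocyclohex-3-ene-1-carboxylate (C5 and C6 as in 12, C1 epimers) | C=CCOC(=O)C1C(=O)C=C[C@](C)(O)[C@H]1CC[C@@](C)(O[Si](C)(C)C(C)(C)C)CCO[Si](C)(C)C(C)(C)C
F6 | step 6 | (4R,5S)-5-[(3R)-3,5-bis[(tert-butyldimethylsilyl)oxy]-3-methylpentyl]-4-hydroxy-4-methylcyclohex-2-en-1-one | C1C(=O)C=C[C@](C)(O)[C@H]1CC[C@@](C)(O[Si](C)(C)C(C)(C)C)CCO[Si](C)(C)C(C)(C)C
F7 | step 6 | (4S,5S)-5-[(3R)-3,5-bis[(tert-butyldimethylsilyl)oxy]-3-methylpentyl]-4-hydroxy-4,6-dimethylcyclohex-2-en-1-one (C6 epimers) | CC1C(=O)C=C[C@](C)(O)[C@H]1CC[C@@](C)(O[Si](C)(C)C(C)(C)C)CCO[Si](C)(C)C(C)(C)C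
F8 | step 6 | (4S,5S)-5-[(3R)-3,5-bis[(tert-butyldimethylsilyl)oxy]-3-methylpentyl]-4-hydroxy-4,6,6-trimethylcyclohex-2-en-1-one | CC1(C)C(=O)C=C[C@](C)(O)[C@H]1CC[C@@](C)(O[Si](C)(C)C(C)(C)C)CCO[Si](C)(C)C(C)(C)C
F9 | step 7 | (4S,5S)-5-[(3R)-3,5-bis[(tert-butyldimethylsilyl)oxy]-3-methylpentyl]-4-hydroxy-4,6-dimethylcyclohex-2-en-1-one (C6 epimers) | CC1C(=O)C=C[C@](C)(O)[C@H]1CC[C@@](C)(O[Si](C)(C)C(C)(C)C)CCO[Si](C)(C)C(C)(C)C
F10 | step 7 | (4S,5S)-5-[(3R)-3,5-bis[(tert-butyldimethylsilyl)oxy]-3-methylpentyl]-4-hydroxy-4,6,6-trimethylcyclohex-2-en-1-one | CC1(C)C(=O)C=C[C@](C)(O)[C@H]1CC[C@@](C)(O[Si](C)(C)C(C)(C)C)CCO[Si](C)(C)C(C)(C)C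
F11 | step 8 | 3-[(3R)-3,5-bis[(tert-butyldimethylsilyl)oxy]-3-methylpentyl]-2,2,4-trimethylcyclohexane-1,4-diol (C3 and C4 as in 14, C1 epimers) | CC1(C)C(O)CC[C@](C)(O)[C@H]1CC[C@@](C)(O[Si](C)(C)C(C)(C)C)CCO[Si](C)(C)C(C)(C)C
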